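## Retrosynthetic overview

- The plan rests on central ring B (atoms B1–B6), a 1,2,4,5-tetrasubstituted resorcinol: carbon at B1 (C3 of the upper chroman) and B5 (C4 of the lower chroman), free OH at B2, OMe at B4, H at B3 and B6.
- Ring B is cut across B1–B6 and B4–B5 into a 1,1-dimethoxy-3-silyloxydiene carrying the finished (R)-7-benzyloxychroman-3-yl group and a ring D ethynyl ketone; cycloaddition and aromatisation give the ring D–CO–ring B benzophenone.
- The diene comes from (S)-7-benzyloxychroman-3-carboxylic acid (asymmetric hydrogenation of the chromene acid) by Arndt–Eistert homologation, acylation of 1,1-dimethoxyethene and silylation; the ynone comes from the same salicylaldehyde.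
- The lower half follows from the benzophenone: ortho-quinone methide from ring D, isothiourea-catalysed annulation with the ring F arylacetic acid (C3–C4 bond, C4 set), epimerisation to trans, lactone reduction, Mitsunobu closure, debenzylation.
- Ring order: upper pyran ring (on ring A), then ring B (key step), then lower pyran ring (on ring D).

Key step: step 12

Assumption: the sense of induction in steps 4 and 21 is taken from the accepted facial models and from the cis course usual for amidine-catalysed ortho-quinone methide annulations; both catalysts exist in both hands, so a wrong sense seen on a first small run would be corrected by using the antipode.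

## Route

Step 1
Reactants: 1 2,4-dihydroxybenzaldehyde
Product: 2 4-(benzyloxy)-2-hydroxybenzaldehyde
Conditions: BnBr (1.05 equiv), NaHCO3, MeCN, 80 °C
Reagents that add atoms: benzyl bromide, BrCc1ccccc1
Why: Williamson etherification with a weak base alkylates only the 4-OH, because the 2-OH is tied up in a hydrogen bond to the aldehyde.

Step 2
Reactants: 2 4-(benzyloxy)-2-hydroxybenzaldehyde; 3 acrylonitrile
Product: 4 7-(benzyloxy)-2H-chromene-3-carbonitrile
Conditions: DABCO (0.5 equiv), neat acrylonitrile, 80 °C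
Reagents that add atoms: none
Why: Oxa-Michael addition of the phenoxide, intramolecular Baylis–Hillman-type aldol onto the aldehyde and dehydration close the upper pyran ring, a standard chromene annulation of salicylaldehydes.

Step 3
Reactants: 4 7-(benzyloxy)-2H-chromene-3-carbonitrile
Product: 5 7-(benzyloxy)-2H-chromene-3-carboxylic acid
Conditions: 10% aq NaOH, reflux; then HCl to pH 2
Reagents that add atoms: sodium hydroxide, [Na+].[OH-]; water, O
Why: Alkaline nitrile hydrolysis gives the conjugated acid, and the aryl benzyl ether is inert to hot base.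

Step 4
Reactants: 5 7-(benzyloxy)-2H-chromene-3-carboxylic acid
Product: 6 (S)-7-(benzyloxy)chroman-3-carboxylic acid
Conditions: H2 (6 atm), [Ir(cod)(SIPHOX)][B(C6H3(CF3)2)4] (1 mol%, chiral spiro phosphine–oxazoline ligand), Et3N (0.5 equiv), MeOH, rt; acid work-up
Reagents that add atoms: none
Why: Carboxylate-directed asymmetric hydrogenation of the unsaturated heterocyclic acid adds H2 to one face of C3=C4 under control of the spiro ligand and sets C3 as S, while the homogeneous catalyst leaves the benzyl ether alone.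

Step 5
Reactants: 6 (S)-7-(benzyloxy)chroman-3-carboxylic acid
Product: 8 (S)-1-[7-(benzyloxy)chroman-3-yl]-2-diazoethan-1-one, via isobutyl carbonic mixed anhydride 7 (not isolated)
Conditions: iBuOCOCl, N-methylmorpholine, THF, −15 °C; then CH2N2, Et2O, 0 °C
Reagents that add atoms: diazomethane, C=[N+]=[N-]
Why: First half of the Arndt–Eistert homologation; cold mixed-anhydride activation avoids enolisation of the α-stereocentre (and ring opening by loss of the β-aryloxide) before diazomethane is acylated.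

Step 6
Reactants: 8 (S)-1-[7-(benzyloxy)chroman-3-yl]-2-diazoethan-1-one
Product: 10 (R)-2-[7-(benzyloxy)chroman-3-yl]acetic acid, via ketene 9 (not isolated)
Conditions: PhCO2Ag (10 mol%), Et3N, THF/H2O (9:1), −20 °C → rt, dark
Reagents that add atoms: water, O
Why: Silver-promoted Wolff rearrangement moves the chroman C3 carbon with retention and water traps the ketene; the geometry is unchanged and the descriptor changes to R only by priority.

Step 7
Reactants: 10 (R)-2-[7-(benzyloxy)chroman-3-yl]acetic acid; 11 1,1-dimethoxyethene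
Product: 13 (R)-1-[7-(benzyloxy)chroman-3-yl]-4,4-dimethoxybut-3-en-2-one, via acid chloride 12 (not isolated)
Conditions: (COCl)2, DMF (cat.), CH2Cl2, 0 °C → rt, evaporate; then 11 (2.2 equiv), Et2O, 0 °C → rt; base-washed alumina
Reagents that add atoms: none
Why: C-acylation of the ketene acetal by the acid chloride and loss of HCl (taken up by the second equivalent of ketene acetal) is the classical route to acyl ketene acetals, and the stereocentre is now β to the carbonyl and safe.

Step 8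
Reactants: 13 (R)-1-[7-(benzyloxy)chroman-3-yl]-4,4-dimethoxybut-3-en-2-one
Product: 14 (R)-7-(benzyloxy)-3-[(1Z)-4,4-dimethoxy-2-(trimethylsilyloxy)buta-1,3-dien-1-yl]chroman
Conditions: TMSOTf, Et3N, Et2O, 0 °C; filtered under argon, used crude
Reagents that add atoms: trimethylsilyl trifluoromethanesulfonate, C[Si](C)(C)OS(=O)(=O)C(F)(F)F
Why: Soft enolisation silylates the vinylogous ester oxygen and removes the only available α-proton (the CH2 next to the chroman), and the Z enol ether is expected because it avoids allylic strain between the chroman and the ketene acetal arm.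

Step 9
Reactants: 2 4-(benzyloxy)-2-hydroxybenzaldehyde
Product: 15 4-(benzyloxy)-2-(methoxymethoxy)benzaldehyde
Conditions: MOMCl, iPr2NEt, CH2Cl2, 0 °C → rt
Reagents that add atoms: chloromethyl methyl ether, COCCl
Why: O-Alkylation gives an acetal that later comes off under mild acid without touching benzyl ethers.

Step 10
Reactants: 15 4-(benzyloxy)-2-(methoxymethoxy)benzaldehyde; 16 ethynylmagnesium bromide
Product: 17 rac-1-[4-(benzyloxy)-2-(methoxymethoxy)phenyl]prop-2-yn-1-ol
Conditions: THF, 0 °C; then H2O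
Reagents that add atoms: none
Why: Grignard 1,2-addition to the aldehyde; the carbinol centre is racemic and is removed in the next step.

Step 11
Reactants: 17 rac-1-[4-(benzyloxy)-2-(methoxymethoxy)phenyl]prop-2-yn-1-ol
Product: 18 1-[4-(benzyloxy)-2-(methoxymethoxy)phenyl]prop-2-yn-1-one
Conditions: MnO2 (activated), CH2Cl2, rt
Reagents that add atoms: none
Why: MnO2 oxidises the benzylic–propargylic alcohol selectively under neutral conditions that spare the acetal and the terminal alkyne.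

Step 12
Reactants: 14 (R)-7-(benzyloxy)-3-[(1Z)-4,4-dimethoxy-2-(trimethylsilyloxy)buta-1,3-dien-1-yl]chroman; 18 1-[4-(benzyloxy)-2-(methoxymethoxy)phenyl]prop-2-yn-1-one
Product: 21 [4-(benzyloxy)-2-(methoxymethoxy)phenyl]{5-[(3R)-7-(benzyloxy)chroman-3-yl]-4-hydroxy-2-methoxyphenyl}methanone, via cyclohexadiene cycloadduct 19 (not isolated), via aryl trimethylsilyl ether 20 (not isolated)
Conditions: toluene, rt → 60 °C (14 in 1.3-fold excess); then K2CO3 (0.2 equiv), MeOH, rt
Reagents that add atoms: none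
Why: The electron-rich diene and the electron-poor ynone combine in a normal-demand, concerted but strongly asynchronous [4+2] cycloaddition in which the chroman-bearing diene terminus bonds first to the unsubstituted β-carbon of the ynone (B1–B6) and the ketene acetal carbon then bonds to the acyl-bearing α-carbon (B4–B5). This is the known Diels–Alder/aromatisation of 1,1-dialkoxy-3-silyloxydienes with acetylenic ketones that gives resorcinol monoethers. Ring B is the only ring closed, in the [4+2] mode from the s-cis diene; cycloadduct 19 then loses methanol (doubly allylic ring C–H and one ketal methoxy group) to give silyl ether 20, which K2CO3/MeOH cleaves to phenol 21. No stereocentre is formed, since the sp3 ring carbon of 19 disappears on aromatisation, and the non-acidic C3 of the upper chroman lies outside the reacting π-system and is carried through unchanged. The step needs complete regioselectivity, secured by the matched push–pull polarisation of the pair (the diene terminus remote from the ketene acetal is the most nucleophilic carbon, the ynone β-carbon the most electrophilic), which places OMe ortho and OH para to the new ketone and fixes the methyl-versus-hydrogen choice on the two oxygens. It also needs a reachable s-cis diene, secured by the Z silyl enol ether that holds the chroman on the outside.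

Step 13
Reactants: 22 2,6-dimethoxyphenol
Product: 23 2-(benzyloxy)-1,3-dimethoxybenzene
Conditions: BnBr, K2CO3, DMF, rt
Reagents that add atoms: benzyl bromide, BrCc1ccccc1
Why: Williamson benzylation of the only hydroxyl.

Step 14
Reactants: 23 2-(benzyloxy)-1,3-dimethoxybenzene
Product: 24 3-(benzyloxy)-1-bromo-2,4-dimethoxybenzene
Conditions: NBS, MeCN, 0 °C → rt
Reagents that add atoms: N-bromosuccinimide, O=C1CCC(=O)N1Br
Why: Electrophilic bromination of a 1,2,3-trialkoxybenzene goes to C4 (para to one methoxy, ortho to the other), because the twisted central alkoxy group does not activate C5.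

Step 15
Reactants: 24 3-(benzyloxy)-1-bromo-2,4-dimethoxybenzene; 25 diethyl malonate
Product: 26 diethyl 2-[3-(benzyloxy)-2,4-dimethoxyphenyl]malonate
Conditions: Pd2(dba)3 (1 mol%), P(tBu)3·HBF4 (4 mol%), K3PO4, toluene, 80 °C
Reagents that add atoms: none
Why: Palladium-catalysed α-arylation of a malonate tolerates electron-rich ortho-substituted aryl bromides when a bulky trialkylphosphine is used.

Step 16
Reactants: 26 diethyl 2-[3-(benzyloxy)-2,4-dimethoxyphenyl]malonate
Product: 28 2-[3-(benzyloxy)-2,4-dimethoxyphenyl]acetic acid, via arylmalonic acid 27 (not isolated)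
Conditions: NaOH, EtOH/H2O, reflux; then HCl to pH 1, 70 °C
Reagents that add atoms: sodium hydroxide, [Na+].[OH-]
Why: Saponification followed by the easy thermal decarboxylation of an arylmalonic acid gives the ring F arylacetic acid.

Step 17
Reactants: 21 [4-(benzyloxy)-2-(methoxymethoxy)phenyl]{5-[(3R)-7-(benzyloxy)chroman-3-yl]-4-hydroxy-2-methoxyphenyl}methanone
Product: 29 {4-(benzyloxy)-5-[(3R)-7-(benzyloxy)chroman-3-yl]-2-methoxyphenyl}[4-(benzyloxy)-2-(methoxymethoxy)phenyl]methanone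
Conditions: BnBr, K2CO3, DMF, rt
Reagents that add atoms: benzyl bromide, BrCc1ccccc1
Why: The B2 phenol, para to the ketone, is acidic and alkylates readily; capping it prevents a para-quinone methide from ring B in the later ionisation.

Step 18
Reactants: 29 {4-(benzyloxy)-5-[(3R)-7-(benzyloxy)chroman-3-yl]-2-methoxyphenyl}[4-(benzyloxy)-2-(methoxymethoxy)phenyl]methanone
Product: 30 {4-(benzyloxy)-5-[(3R)-7-(benzyloxy)chroman-3-yl]-2-methoxyphenyl}[4-(benzyloxy)-2-hydroxyphenyl]methanone
Conditions: HCl (3 M aq, cat.), MeOH/THF, 45 °C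
Reagents that add atoms: none
Why: Acid-catalysed acetal exchange with methanol removes the methoxymethyl group at the ketone stage, where no ionisable benzylic alcohol is present, and benzyl and methyl ethers survive.

Step 19
Reactants: 30 {4-(benzyloxy)-5-[(3R)-7-(benzyloxy)chroman-3-yl]-2-methoxyphenyl}[4-(benzyloxy)-2-hydroxyphenyl]methanone
Product: 31 5-(benzyloxy)-2-[{4-(benzyloxy)-5-[(3R)-7-(benzyloxy)chroman-3-yl]-2-methoxyphenyl}(hydroxy)methyl]phenol (carbinol epimer mixture)
Conditions: NaBH4, THF/MeOH, 0 °C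
Reagents that add atoms: none
Why: Hydride reduction of the diaryl ketone at low temperature stops at the benzhydrol; the carbinol configuration does not matter because this carbon becomes sp2 in the quinone methide.

Step 20
Reactants: 31 5-(benzyloxy)-2-[{4-(benzyloxy)-5-[(3R)-7-(benzyloxy)chroman-3-yl]-2-methoxyphenyl}(hydroxy)methyl]phenol (carbinol epimer mixture)
Product: 32 5-(benzyloxy)-2-[{4-(benzyloxy)-5-[(3R)-7-(benzyloxy)chroman-3-yl]-2-methoxyphenyl}(4-methylphenylsulfonyl)methyl]phenol (epimer mixture)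
Conditions: p-TolSO2Na (3 equiv), HCO2H, CH2Cl2/H2O, rt
Reagents that add atoms: sodium p-toluenesulfinate, Cc1ccc(cc1)S(=O)[O-].[Na+]
Why: Mild acid ionises the electron-rich benzhydrol and sulfinate traps the cation at sulfur, giving the usual shelf-stable precursor that releases an ortho-quinone methide with base.

Step 21
Reactants: 32 5-(benzyloxy)-2-[{4-(benzyloxy)-5-[(3R)-7-(benzyloxy)chroman-3-yl]-2-methoxyphenyl}(4-methylphenylsulfonyl)methyl]phenol (epimer mixture); 28 2-[3-(benzyloxy)-2,4-dimethoxyphenyl]acetic acid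
Product: 35 (3S,4S)-7-(benzyloxy)-3-[3-(benzyloxy)-2,4-dimethoxyphenyl]-4-{4-(benzyloxy)-5-[(3R)-7-(benzyloxy)chroman-3-yl]-2-methoxyphenyl}chroman-2-one, via pivalic mixed anhydride 33 (not isolated), via ortho-quinone methide 34 (not isolated)
Conditions: 28 (1.5 equiv), PivCl, iPr2NEt, CH2Cl2, 0 °C; then 32, (S)-BTM (benzotetramisole, 10 mol%), iPr2NEt, 0 °C → rt
Reagents that add atoms: none
Why: In this isothiourea-catalysed formal [4+2] annulation the catalyst is acylated by the mixed anhydride and forms a planar Z ammonium enolate (held by the O···S contact) that adds to the base-released quinone methide on the face away from the catalyst phenyl group before the phenoxide lactonises and frees the catalyst, so the catalyst sets C4 as S and, kinetically, C3 as S (cis).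

Step 22
Reactants: 35 (3S,4S)-7-(benzyloxy)-3-[3-(benzyloxy)-2,4-dimethoxyphenyl]-4-{4-(benzyloxy)-5-[(3R)-7-(benzyloxy)chroman-3-yl]-2-methoxyphenyl}chroman-2-one
Product: 36 (3R,4S)-7-(benzyloxy)-3-[3-(benzyloxy)-2,4-dimethoxyphenyl]-4-{4-(benzyloxy)-5-[(3R)-7-(benzyloxy)chroman-3-yl]-2-methoxyphenyl}chroman-2-one
Conditions: DBU (0.2 equiv), CH2Cl2, rt
Reagents that add atoms: none
Why: Base equilibration through the lactone enolate inverts the acidic C3 (α to carbonyl and aryl) to the more stable trans-diaryl arrangement (3R), while the non-acidic C4 stays S.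

Step 23
Reactants: 36 (3R,4S)-7-(benzyloxy)-3-[3-(benzyloxy)-2,4-dimethoxyphenyl]-4-{4-(benzyloxy)-5-[(3R)-7-(benzyloxy)chroman-3-yl]-2-methoxyphenyl}chroman-2-one
Product: 37 (2R,3S)-2-[3-(benzyloxy)-2,4-dimethoxyphenyl]-3-{4-(benzyloxy)-5-[(3R)-7-(benzyloxy)chroman-3-yl]-2-methoxyphenyl}-3-[4-(benzyloxy)-2-hydroxyphenyl]propan-1-ol
Conditions: LiAlH4, THF, 0 °C; then H2O/NaOH work-up
Reagents that add atoms: none
Why: Hydride reduction of the aryl ester opens the lactone to the phenol and the primary alcohol faster than any enolisation, so both stereocentres are kept.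

Step 24
Reactants: 37 (2R,3S)-2-[3-(benzyloxy)-2,4-dimethoxyphenyl]-3-{4-(benzyloxy)-5-[(3R)-7-(benzyloxy)chroman-3-yl]-2-methoxyphenyl}-3-[4-(benzyloxy)-2-hydroxyphenyl]propan-1-ol
Product: 38 (3R,4S)-7-(benzyloxy)-3-[3-(benzyloxy)-2,4-dimethoxyphenyl]-4-{4-(benzyloxy)-5-[(3R)-7-(benzyloxy)chroman-3-yl]-2-methoxyphenyl}chroman
Conditions: PPh3, DIAD, THF, 0 °C → rt
Reagents that add atoms: none
Why: Intramolecular Mitsunobu etherification, in which the only free phenol displaces the activated primary alcohol in a 6-exo closure of the lower pyran ring at a carbon that is not stereogenic.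

Step 25
Reactants: 38 (3R,4S)-7-(benzyloxy)-3-[3-(benzyloxy)-2,4-dimethoxyphenyl]-4-{4-(benzyloxy)-5-[(3R)-7-(benzyloxy)chroman-3-yl]-2-methoxyphenyl}chroman
Product: 39 (3R,4S)-3-(3-hydroxy-2,4-dimethoxyphenyl)-4-{4-hydroxy-5-[(3R)-7-hydroxychroman-3-yl]-2-methoxyphenyl}chroman-7-ol (CNP0202416.1)
Conditions: H2 (1 atm), 10% Pd/C, EtOAc/MeOH, rt
Reagents that add atoms: none
Why: Hydrogenolysis cleaves the four O-benzyl groups, while the alkyl aryl ethers of both pyran rings, the methyl ethers and the triarylmethane C–H are not cleaved under these conditions.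

## Compound list

1 | 2,4-dihydroxybenzaldehyde | O=Cc1ccc(O)cc1O | starting material
2 | 4-(benzyloxy)-2-hydroxybenzaldehyde | O=Cc1ccc(OCc2ccccc2)cc1O | intermediate
3 | acrylonitrile | C=CC#N | starting material
4 | 7-(benzyloxy)-2H-chromene-3-carbonitrile | N#CC1=Cc2ccc(OCc3ccccc3)cc2OC1 | intermediate
5 | 7-(benzyloxy)-2H-chromene-3-carboxylic acid | OC(=O)C1=Cc2ccc(OCc3ccccc3)cc2OC1 | intermediate
6 | (S)-7-(benzyloxy)chroman-3-carboxylic acid | OC(=O)[C@@H]1COc2cc(OCc3ccccc3)ccc2C1 | intermediate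
7 | isobutyl carbonic mixed anhydride of 6 | CC(C)COC(=O)OC(=O)[C@@H]1COc2cc(OCc3ccccc3)ccc2C1 | intermediate
8 | (S)-1-[7-(benzyloxy)chroman-3-yl]-2-diazoethan-1-one | [N-]=[N+]=CC(=O)[C@@H]1COc2cc(OCc3ccccc3)ccc2C1 | intermediate
9 | (R)-2-[7-(benzyloxy)chroman-3-yl]ethenone (ketene) | O=C=C[C@@H]1COc2cc(OCc3ccccc3)ccc2C1 | intermediate
10 | (R)-2-[7-(benzyloxy)chroman-3-yl]acetic acid | OC(=O)C[C@@H]1COc2cc(OCc3ccccc3)ccc2C1 | intermediate
11 | 1,1-dimethoxyethene | C=C(OC)OC | starting material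
12 | (R)-2-[7-(benzyloxy)chroman-3-yl]acetyl chloride | ClC(=O)C[C@@H]1COc2cc(OCc3ccccc3)ccc2C1 | intermediate
13 | (R)-1-[7-(benzyloxy)chroman-3-yl]-4,4-dimethoxybut-3-en-2-one | COC(OC)=CC(=O)C[C@@H]1COc2cc(OCc3ccccc3)ccc2C1 | intermediate
14 | (R)-7-(benzyloxy)-3-[(1Z)-4,4-dimethoxy-2-(trimethylsilyloxy)buta-1,3-dien-1-yl]chroman | COC(OC)=C/C(O[Si](C)(C)C)=C/[C@@H]1COc2cc(OCc3ccccc3)ccc2C1 | intermediate
15 | 4-(benzyloxy)-2-(methoxymethoxy)benzaldehyde | O=Cc1ccc(OCc2ccccc2)cc1OCOC | intermediate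
16 | ethynylmagnesium bromide | C#C[Mg]Br | starting material
17 | rac-1-[4-(benzyloxy)-2-(methoxymethoxy)phenyl]prop-2-yn-1-ol | C#CC(O)c1ccc(OCc2ccccc2)cc1OCOC | intermediate
18 | 1-[4-(benzyloxy)-2-(methoxymethoxy)phenyl]prop-2-yn-1-one | C#CC(=O)c1ccc(OCc2ccccc2)cc1OCOC | intermediate
19 | [4-(benzyloxy)-2-(methoxymethoxy)phenyl]{3-[(3R)-7-(benzyloxy)chroman-3-yl]-6,6-dimethoxy-4-(trimethylsilyloxy)cyclohexa-1,4-dien-1-yl}methanone | COC1(OC)C=C(O[Si](C)(C)C)C([C@@H]2COc3cc(OCc4ccccc4)ccc3C2)C=C1C(=O)c1ccc(OCc2ccccc2)cc1OCOC | intermediate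
20 | [4-(benzyloxy)-2-(methoxymethoxy)phenyl]{5-[(3R)-7-(benzyloxy)chroman-3-yl]-2-methoxy-4-(trimethylsilyloxy)phenyl}methanone | COc1cc(O[Si](C)(C)C)c([C@@H]2COc3cc(OCc4ccccc4)ccc3C2)cc1C(=O)c1ccc(OCc2ccccc2)cc1OCOC | intermediate
21 | [4-(benzyloxy)-2-(methoxymethoxy)phenyl]{5-[(3R)-7-(benzyloxy)chroman-3-yl]-4-hydroxy-2-methoxyphenyl}methanone | COc1cc(O)c([C@@H]2COc3cc(OCc4ccccc4)ccc3C2)cc1C(=O)c1ccc(OCc2ccccc2)cc1OCOC | intermediate
22 | 2,6-dimethoxyphenol | COc1cccc(OC)c1O | starting material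
23 | 2-(benzyloxy)-1,3-dimethoxybenzene | COc1cccc(OC)c1OCc1ccccc1 | intermediate
24 | 3-(benzyloxy)-1-bromo-2,4-dimethoxybenzene | COc1ccc(Br)c(OC)c1OCc1ccccc1 | intermediate
25 | diethyl malonate | CCOC(=O)CC(=O)OCC | starting material
26 | diethyl 2-[3-(benzyloxy)-2,4-dimethoxyphenyl]malonate | CCOC(=O)C(C(=O)OCC)c1ccc(OC)c(OCc2ccccc2)c1OC | intermediate
27 | 2-[3-(benzyloxy)-2,4-dimethoxyphenyl]malonic acid | OC(=O)C(C(=O)O)c1ccc(OC)c(OCc2ccccc2)c1OC | intermediate
28 | 2-[3-(benzyloxy)-2,4-dimethoxyphenyl]acetic acid | OC(=O)Cc1ccc(OC)c(OCc2ccccc2)c1OC | intermediate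
29 | {4-(benzyloxy)-5-[(3R)-7-(benzyloxy)chroman-3-yl]-2-methoxyphenyl}[4-(benzyloxy)-2-(methoxymethoxy)phenyl]methanone | COc1cc(OCc2ccccc2)c([C@@H]2COc3cc(OCc4ccccc4)ccc3C2)cc1C(=O)c1ccc(OCc2ccccc2)cc1OCOC | intermediate
30 | {4-(benzyloxy)-5-[(3R)-7-(benzyloxy)chroman-3-yl]-2-methoxyphenyl}[4-(benzyloxy)-2-hydroxyphenyl]methanone | COc1cc(OCc2ccccc2)c([C@@H]2COc3cc(OCc4ccccc4)ccc3C2)cc1C(=O)c1ccc(OCc2ccccc2)cc1O | intermediate
31 | 5-(benzyloxy)-2-[{4-(benzyloxy)-5-[(3R)-7-(benzyloxy)chroman-3-yl]-2-methoxyphenyl}(hydroxy)methyl]phenol (carbinol epimer mixture) | COc1cc(OCc2ccccc2)c([C@@H]2COc3cc(OCc4ccccc4)ccc3C2)cc1C(O)c1ccc(OCc2ccccc2)cc1O | intermediate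
32 | 5-(benzyloxy)-2-[{4-(benzyloxy)-5-[(3R)-7-(benzyloxy)chroman-3-yl]-2-methoxyphenyl}(4-methylphenylsulfonyl)methyl]phenol (epimer mixture) | COc1cc(OCc2ccccc2)c([C@@H]2COc3cc(OCc4ccccc4)ccc3C2)cc1C(c1ccc(OCc2ccccc2)cc1O)S(=O)(=O)c1ccc(C)cc1 | intermediate
33 | 2-[3-(benzyloxy)-2,4-dimethoxyphenyl]acetic pivalic anhydride | CC(C)(C)C(=O)OC(=O)Cc1ccc(OC)c(OCc2ccccc2)c1OC | intermediate
34 | 3-(benzyloxy)-6-[{4-(benzyloxy)-5-[(3R)-7-(benzyloxy)chroman-3-yl]-2-methoxyphenyl}methylidene]cyclohexa-2,4-dien-1-one | COc1cc(OCc2ccccc2)c([C@@H]2COc3cc(OCc4ccccc4)ccc3C2)cc1C=C1C=CC(OCc2ccccc2)=CC1=O | intermediate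
35 | (3S,4S)-7-(benzyloxy)-3-[3-(benzyloxy)-2,4-dimethoxyphenyl]-4-{4-(benzyloxy)-5-[(3R)-7-(benzyloxy)chroman-3-yl]-2-methoxyphenyl}chroman-2-one (cis) | COc1cc(OCc2ccccc2)c([C@@H]2COc3cc(OCc4ccccc4)ccc3C2)cc1[C@@H]1c2ccc(OCc3ccccc3)cc2OC(=O)[C@@H]1c1ccc(OC)c(OCc2ccccc2)c1OC | intermediate
36 | (3R,4S)-7-(benzyloxy)-3-[3-(benzyloxy)-2,4-dimethoxyphenyl]-4-{4-(benzyloxy)-5-[(3R)-7-(benzyloxy)chroman-3-yl]-2-methoxyphenyl}chroman-2-one (trans) | COc1cc(OCc2ccccc2)c([C@@H]2COc3cc(OCc4ccccc4)ccc3C2)cc1[C@@H]1c2ccc(OCc3ccccc3)cc2OC(=O)[C@H]1c1ccc(OC)c(OCc2ccccc2)c1OC | intermediate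
37 | (2R,3S)-2-[3-(benzyloxy)-2,4-dimethoxyphenyl]-3-{4-(benzyloxy)-5-[(3R)-7-(benzyloxy)chroman-3-yl]-2-methoxyphenyl}-3-[4-(benzyloxy)-2-hydroxyphenyl]propan-1-ol | COc1cc(OCc2ccccc2)c([C@@H]2COc3cc(OCc4ccccc4)ccc3C2)cc1[C@@H]([C@@H](CO)c1ccc(OC)c(OCc2ccccc2)c1OC)c1ccc(OCc2ccccc2)cc1O | intermediate
38 | (3R,4S)-7-(benzyloxy)-3-[3-(benzyloxy)-2,4-dimethoxyphenyl]-4-{4-(benzyloxy)-5-[(3R)-7-(benzyloxy)chroman-3-yl]-2-methoxyphenyl}chroman | COc1cc(OCc2ccccc2)c([C@@H]2COc3cc(OCc4ccccc4)ccc3C2)cc1[C@@H]1c2ccc(OCc3ccccc3)cc2OC[C@H]1c1ccc(OC)c(OCc2ccccc2)c1OC | intermediate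
39 | (3R,4S)-3-(3-hydroxy-2,4-dimethoxyphenyl)-4-{4-hydroxy-5-[(3R)-7-hydroxychroman-3-yl]-2-methoxyphenyl}chroman-7-ol | COc1cc(O)c([C@@H]2COc3cc(O)ccc3C2)cc1[C@@H]1c2ccc(O)cc2OC[C@H]1c1ccc(OC)c(O)c1OC | target

## Step count and risks

Total step count: 25.
Longest linear sequence: 18 steps (steps 1–8, 12, 17–25).

Steps most likely to fail:

1. Step 12 (key cycloaddition). The cycloaddition may be slow at the hindered, chroman-bearing diene terminus, so that silyl transfer or hydrolysis of the diene and conjugate-addition oligomerisation of the terminal ynone win, or an open-chain Michael adduct forms that does not close.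
 - Fallback, setting out from diene 14 and returning at 30: ring D is no longer carried through the cycloaddition. Diene 14 is heated in neat, excess methyl propiolate (60–80 °C; then K2CO3, MeOH), which raises the bimolecular rate and should give methyl 5-[(3R)-7-(benzyloxy)chroman-3-yl]-4-hydroxy-2-methoxybenzoate F1.
 - BnBr/K2CO3 gives methyl 4-(benzyloxy)-5-[(3R)-7-(benzyloxy)chroman-3-yl]-2-methoxybenzoate F2, and Me(MeO)NH·HCl/iPrMgCl in THF converts it into the N-methoxy-N-methylamide F3.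
 - Separately, 4-bromoresorcinol with MOMCl/iPr2NEt gives 1-bromo-2,4-bis(methoxymethoxy)benzene F4; bromine–lithium exchange (nBuLi, THF, −78 °C) gives 2,4-bis(methoxymethoxy)phenyllithium F5, which adds once to F3 to give {4-(benzyloxy)-5-[(3R)-7-(benzyloxy)chroman-3-yl]-2-methoxyphenyl}[2,4-bis(methoxymethoxy)phenyl]methanone F6.
 - HCl in MeOH removes both acetals to give the 2,4-dihydroxyphenyl ketone F7, and BnBr/NaHCO3 benzylates only its non-chelated 4-OH (the selectivity of step 1) to reach 30.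

2. Step 21 (asymmetric annulation). The enolate may add with poor facial selectivity to the electron-rich quinone methide, or acyl transfer to the phenol and self-condensation of the quinone methide may outrun the catalytic cycle.
 - Fallback, setting out from acid 28 and sulfone 32 and returning at 38 (steps 22–24 are then not needed): enamine catalysis replaces ammonium-enolate catalysis. Acid 28 is reduced (BH3·SMe2, THF) to 2-[3-(benzyloxy)-2,4-dimethoxyphenyl]ethanol F8 and oxidised (Parikh–Doering: SO3·pyridine, DMSO, iPr2NEt) to 2-[3-(benzyloxy)-2,4-dimethoxyphenyl]acetaldehyde F9.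
 - F9 and sulfone 32 with a diphenylprolinol trimethylsilyl ether (20 mol%, the antipode that gives 4S) and NaHCO3 in CH2Cl2 undergo enamine Michael addition to the quinone methide and hemiacetal closure, giving after equilibration of the enolisable C3 the trans (3R,4S)-3,4-diarylchroman-2-ol F10.
 - Ionic reduction of F10 (Et3SiH, BF3·OEt2, CH2Cl2, −78 → 0 °C) through the cyclic oxocarbenium ion gives 38 directly.

3. Step 7 (acyl ketene acetal). The enolisable acid chloride may form a ketene instead of acylating the ketene acetal, and the acyl ketene acetal may hydrolyse on isolation.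
 - Fallback, setting out from acid 10 (and using ynone 18) and returning at 29: the oxygen pattern is set after the ring is made. Acid 10 is activated with carbonyldiimidazole and chain-extended with potassium methyl malonate/MgCl2/Et3N to methyl 4-[(3R)-7-(benzyloxy)chroman-3-yl]-3-oxobutanoate F11.
 - TMSCl/Et3N, then LDA/TMSCl, give the 1-methoxy-1,3-bis(trimethylsilyloxy)diene F12, whose cycloaddition with 18 (toluene, then K2CO3/MeOH) should give the 2,4-dihydroxybenzophenone F13.
 - One equivalent of BnBr/K2CO3 in acetone alkylates only the non-chelated hydroxyl para to the ketone to give the 4-benzyloxy-2-hydroxy compound F14, and MeI/K2CO3 in DMF at 50 °C then methylates the chelated hydroxyl to reach 29.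

## Further compounds

F1 | step 12 | methyl 5-[(3R)-7-(benzyloxy)chroman-3-yl]-4-hydroxy-2-methoxybenzoate | COC(=O)c1cc([C@@H]2COc3cc(OCc4ccccc4)ccc3C2)c(O)cc1OC
F2 | step 12 | methyl 4-(benzyloxy)-5-[(3R)-7-(benzyloxy)chroman-3-yl]-2-methoxybenzoate | COC(=O)c1cc([C@@H]2COc3cc(OCc4ccccc4)ccc3C2)c(OCc2ccccc2)cc1OC
F3 | step 12 | 4-(benzyloxy)-5-[(3R)-7-(benzyloxy)chroman-3-yl]-N,2-dimethoxy-N-methylbenzamide | CON(C)C(=O)c1cc([C@@H]2COc3cc(OCc4ccccc4)ccc3C2)c(OCc2ccccc2)cc1OC
F4 | step 12 | 1-bromo-2,4-bis(methoxymethoxy)benzene | COCOc1ccc(Br)c(OCOC)c1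
F5 | step 12 | 2,4-bis(methoxymethoxy)phenyllithium | [Li]c1ccc(OCOC)cc1OCOC
F6 | step 12 | {4-(benzyloxy)-5-[(3R)-7-(benzyloxy)chroman-3-yl]-2-methoxyphenyl}[2,4-bis(methoxymethoxy)phenyl]methanone | COCOc1ccc(C(=O)c2cc([C@@H]3COc4cc(OCc5ccccc5)ccc4C3)c(OCc3ccccc3)cc2OC)c(OCOC)c1
F7 | step 12 | {4-(benzyloxy)-5-[(3R)-7-(benzyloxy)chroman-3-yl]-2-methoxyphenyl}(2,4-dihydroxyphenyl)methanone | COc1cc(OCc2ccccc2)c([C@@H]2COc3cc(OCc4ccccc4)ccc3C2)cc1C(=O)c1ccc(O)cc1O
F8 | step 21 | 2-[3-(benzyloxy)-2,4-dimethoxyphenyl]ethanol | OCCc1ccc(OC)c(OCc2ccccc2)c1OC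
F9 | step 21 | 2-[3-(benzyloxy)-2,4-dimethoxyphenyl]acetaldehyde | O=CCc1ccc(OC)c(OCc2ccccc2)c1OC
F10 | step 21 | (3R,4S)-7-(benzyloxy)-3-[3-(benzyloxy)-2,4-dimethoxyphenyl]-4-{4-(benzyloxy)-5-[(3R)-7-(benzyloxy)chroman-3-yl]-2-methoxyphenyl}chroman-2-ol (anomer mixture) | COc1cc(OCc2ccccc2)c([C@@H]2COc3cc(OCc4ccccc4)ccc3C2)cc1[C@@H]1c2ccc(OCc3ccccc3)cc2OC(O)[C@H]1c1ccc(OC)c(OCc2ccccc2)c1OC
F11 | step 7 | methyl 4-[(3R)-7-(benzyloxy)chroman-3-yl]-3-oxobutanoate | COC(=O)CC(=O)C[C@@H]1COc2cc(OCc3ccccc3)ccc2C1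
F12 | step 7 | (R)-7-(benzyloxy)-3-[(1Z)-4-methoxy-2,4-bis(trimethylsilyloxy)buta-1,3-dien-1-yl]chroman | COC(O[Si](C)(C)C)=C/C(O[Si](C)(C)C)=C/[C@@H]1COc2cc(OCc3ccccc3)ccc2C1
F13 | step 7 | [4-(benzyloxy)-2-(methoxymethoxy)phenyl]{5-[(3R)-7-(benzyloxy)chroman-3-yl]-2,4-dihydroxyphenyl}methanone | Oc1cc(O)c([C@@H]2COc3cc(OCc4ccccc4)ccc3C2)cc1C(=O)c1ccc(OCc2ccccc2)cc1OCOC
F14 | step 7 | {4-(benzyloxy)-5-[(3R)-7-(benzyloxy)chroman-3-yl]-2-hydroxyphenyl}[4-(benzyloxy)-2-(methoxymethoxy)phenyl]methanone | Oc1cc(OCc2ccccc2)c([C@@H]2COc3cc(OCc4ccccc4)ccc3C2)cc1C(=O)c1ccc(OCc2ccccc2)cc1OCOC
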